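**Plan**
1. Retrosynthesis: the aryl ether O–C11 is cut first (umbelliferone plus a primary alcohol), then the C3–C4 bond of ring A; what is left is ring B with a C5 isopropenyl group, the C12 methyl and a C9 carbonyl, which is (S)-carvone.
2. Forward: two α′-alkylations of (S)-carvone build quaternary C10 (methyl, then allyl); the C9 ketone becomes a dienyl triflate and then the C11 ester; the allyl group becomes the C1–C2–C3 aldehyde arm.
3. Ring A is closed last, on the finished ring B: Fe–H hydrogen-atom transfer to the isopropenyl group gives the tertiary C4 radical, which adds 6-exo to the C3 aldehyde (C3–C4 bond, gem-dimethyl C4 and the C3 oxygen in one step).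
4. Feature that allows this: C4 is a gem-dimethyl quaternary carbon between carbinol C3 and ring-fusion C5, i.e. a hydrogenated isopropenyl carbon bonded to a carbonyl carbon, with C5 and C10 already trans on ring B.
5. Stereochemistry: C5 from carvone; C10 by alkylation anti to isopropenyl (hence the trans ring fusion); C3 (axial OH) by L-Selectride on the 3-ketone; C9 by kinetic α-protonation of the ester dienolate anti to the angular methyl, which also creates the 6,8(12)-diene.
6. End game: ester reduction and Mitsunobu etherification with umbelliferone.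

Key step: step 7

Remark: locants C1–C12 are drimane locants (ring A = C1–C5 and C10; ring B = C5–C10; C11 = CH2O on C9; C12 = exocyclic CH2 on C8). The C3 configuration formed in step 7 is not relied on, because both epimers give one ketone in step 8.

**Step 1**
Reactants: 1 (S)-(+)-carvone
Product: 3 (5S)-6-methylcarvone (C6 epimer mixture), via lithium α′-dienolate of carvone 2 (not isolated)
Conditions: LDA (1.05 equiv), THF, −78 °C; MeI, −78 → 0 °C
Reagents that add atoms: iodomethane (CI)
Why: Kinetic α′-deprotonation gives the cross-conjugated lithium dienolate, whose C-methylation (enolate alkylation) installs the future C10 methyl; the C6 epimer composition is irrelevant because this centre is re-enolized in step 2.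

**Step 2**
Reactants: 3 (5S)-6-methylcarvone
Product: 5 (5R,6R)-6-allyl-6-methylcarvone (allyl trans to isopropenyl), via lithium enolate of 6-methylcarvone 4 (not isolated)
Conditions: LDA (1.1 equiv), THF, −78 → −20 °C; allyl bromide, DMPU, −78 °C → rt
Reagents that add atoms: allyl bromide (C=CCBr)
Why: Enolate alkylation of the tetrasubstituted α′-enolate should occur on the face anti to the neighbouring C5 isopropenyl group (1,2-induction), so the quaternary carbon forms with allyl trans and methyl cis to isopropenyl, the C5/C10 relationship of a trans-decalin.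

**Step 3**
Reactants: 5 (5R,6R)-6-allyl-6-methylcarvone
Product: 7 (5R,6R)-6-allyl-2,6-dimethyl-5-(prop-1-en-2-yl)cyclohexa-1,3-dien-1-yl triflate, via potassium dienolate 6 (not isolated)
Conditions: KHMDS (1.1 equiv), THF, −78 → 0 °C; PhNTf2, −78 °C → rt
Reagents that add atoms: N-phenylbis(trifluoromethanesulfonimide) (O=S(=O)(N(c1ccccc1)S(=O)(=O)C(F)(F)F)C(F)(F)F)
Why: With the α′ carbon quaternary, only the γ-CH2 (C6) can be deprotonated, so the linear dienolate forms and is O-triflated (enol triflate formation) to the 1-triflyloxy-1,3-diene.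

**Step 4**
Reactants: 7 dienyl triflate
Product: 8 methyl (5R,6R)-6-allyl-2,6-dimethyl-5-(prop-1-en-2-yl)cyclohexa-1,3-diene-1-carboxylate
Conditions: Pd(OAc)2 (5 mol %), dppf (10 mol %), CO (1 atm), Et3N, MeOH/DMF, 60 °C
Reagents that add atoms: carbon monoxide ([C-]#[O+]); methanol (CO)
Why: Pd-catalysed methoxycarbonylation of the enol triflate (oxidative addition, CO insertion, methanolysis) brings in C11 at the ester level, and methanol as co-solvent should capture the acyl-palladium before it can insert the pendant allyl group.

**Step 5**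
Reactants: 8 methyl dienoate with allyl arm
Product: 10 methyl (5R,6R)-6-(3-hydroxypropyl)-2,6-dimethyl-5-(prop-1-en-2-yl)cyclohexa-1,3-diene-1-carboxylate, via alkyl(disiamyl)borane 9 (not isolated)
Conditions: Sia2BH (1.3 equiv), THF, 0 °C; then 30% H2O2, aq. NaOH, 0 °C
Reagents that add atoms: hydrogen peroxide (OO)
Why: Anti-Markovnikov hydroboration–oxidation; the bulky dialkylborane should react with the monosubstituted allyl terminus much faster than with the hindered 1,1-disubstituted isopropenyl group or the electron-poor tetrasubstituted dienoate.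

**Step 6**
Reactants: 10 primary alcohol
Product: 11 methyl (5R,6R)-2,6-dimethyl-6-(3-oxopropyl)-5-(prop-1-en-2-yl)cyclohexa-1,3-diene-1-carboxylate
Conditions: Dess–Martin periodinane (1.2 equiv), NaHCO3, CH2Cl2, 0 °C → rt
Reagents that add atoms: none
Why: Dess–Martin oxidation of the primary alcohol stops at the aldehyde under buffered neutral conditions that leave the ester, the diene and the isopropenyl group untouched.

**Step 7**
Reactants: 11 aldehyde
Product: 14 methyl (4aS,6R,8aR)-6-hydroxy-2,5,5,8a-tetramethyl-4a,5,6,7,8,8a-hexahydronaphthalene-1-carboxylate (trans-fused; drawn as the equatorial C3 alcohol), via tertiary C4 radical 12 (not isolated), via C3 alkoxyl radical 13 (not isolated)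
Conditions: Fe(acac)3 (30 mol %), PhSiH3 (2.5 equiv, slow addition), degassed EtOH, 0.02 M, 60 °C
Reagents that add atoms: none
Why: The iron hydride formed from Fe(acac)3, PhSiH3 and EtOH transfers a hydrogen atom to the terminal CH2 of the isopropenyl group (Markovnikov HAT), giving the tertiary C4 radical that already carries both methyls of the gem-dimethyl carbon; this radical adds to the tethered C3 aldehyde and the alkoxyl radical is reduced by Fe(II)/EtOH to the alcohol. The closest known reaction types are the iron-catalysed HAT-initiated reductive radical cyclization of alkene-tethered ketones and the iron-HAT intermolecular addition of unactivated alkenes to aldehydes. Ring A (C3–C4–C5–C10–C1–C2) closes in the 6-exo-trig mode onto the carbonyl carbon through a chair transition state. C4 becomes quaternary but is not stereogenic; the ring fusion should be trans because the C5 and C10 arms were set trans in steps 1–2 and reach each other only when both are pseudo-equatorial; at C3 the carbonyl oxygen should prefer the pseudo-equatorial position, giving mainly the equatorial alcohol, a centre that is not relied on. The step needs HAT at the electron-rich 1,1-disubstituted alkene rather than at the conjugated dienoate, and cyclization rather than simple reduction of the radical: the dienoate is electron-poor, hindered and cannot act as an intramolecular acceptor (only three- or four-membered rings would form), and high dilution with slow silane addition keeps the hydride concentration low while 6-exo addition to an aldehyde is fast.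

**Step 8**
Reactants: 14 C3 alcohol (either epimer)
Product: 15 methyl (4aS,8aR)-2,5,5,8a-tetramethyl-6-oxo-4a,5,6,7,8,8a-hexahydronaphthalene-1-carboxylate
Conditions: Dess–Martin periodinane (1.3 equiv), NaHCO3, CH2Cl2, rt
Reagents that add atoms: none
Why: Dess–Martin oxidation converts either C3 epimer of the neopentyl secondary alcohol into one 3-ketone, erasing the uncontrolled centre without touching the dienoate.

**Step 9**
Reactants: 15 3-ketone
Product: 16 methyl (4aS,6S,8aR)-6-hydroxy-2,5,5,8a-tetramethyl-4a,5,6,7,8,8a-hexahydronaphthalene-1-carboxylate (axial C3–OH, trans to the C10 methyl)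
Conditions: L-Selectride (1.2 equiv), THF, −78 °C; H2O quench
Reagents that add atoms: none
Why: Bulky trialkylborohydride reduction; as in 4,4-dimethyl-3-oxo terpenoids the hydride should arrive along the equatorial trajectory and give the axial alcohol, while the hindered dienoate is not reduced at −78 °C.

**Step 10**
Reactants: 16 conjugated hydroxy dienoate
Product: 18 methyl (1R,4aS,6S,8aR)-6-hydroxy-5,5,8a-trimethyl-2-methylidene-1,2,4a,5,6,7,8,8a-octahydronaphthalene-1-carboxylate, via dilithium alkoxide–dienolate 17 (not isolated)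
Conditions: LDA (3 equiv), THF/DMPU, −78 °C; inverse quench into AcOH/THF, −78 °C
Reagents that add atoms: none
Why: Deconjugative protonation; after O–H deprotonation LDA removes a proton from the C12 methyl syn to the ester (γ-deprotonation), and the cross-conjugated dienolate should be protonated kinetically at the α-carbon C9 from the face opposite the axial C10 methyl, placing the ester cis to that methyl and leaving the 6,8(12)-diene.

**Step 11**
Reactants: 18 β,γ-unsaturated ester
Product: 19 [(1R,4aS,6S,8aR)-6-hydroxy-5,5,8a-trimethyl-2-methylidene-1,2,4a,5,6,7,8,8a-octahydronaphthalen-1-yl]methanol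
Conditions: LiAlH4 (2 equiv), Et2O, −20 → 0 °C; aq. NaOH work-up
Reagents that add atoms: none
Why: Hydride reduction of the ester to the primary alcohol, which at low temperature should not epimerize or reconjugate the doubly activated C9–H.

**Step 12**
Reactants: 19 diol; 20 umbelliferone (7-hydroxycoumarin)
Product: 21 7-{[(1R,4aS,6S,8aR)-6-hydroxy-5,5,8a-trimethyl-2-methylidene-1,2,4a,5,6,7,8,8a-octahydronaphthalen-1-yl]methoxy}-2H-chromen-2-one (CNP0259618.1)
Conditions: PPh3 (1.5 equiv), DIAD (1.5 equiv), THF, 0 °C → rt
Reagents that add atoms: none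
Why: Mitsunobu etherification; the acidic phenol displaces the oxyphosphonium of the primary alcohol, whereas the axial neopentyl C3 alcohol is too hindered to be activated, so no protecting group is needed.

**Compound list**
1 | (S)-(+)-carvone | CC1=CC[C@H](C(C)=C)CC1=O | starting material
2 | lithium α′-dienolate of (S)-carvone | CC1=CC[C@H](C(C)=C)C=C1[O-].[Li+] | intermediate
3 | (5S)-2,6-dimethyl-5-(prop-1-en-2-yl)cyclohex-2-en-1-one (6-methylcarvone, C6 epimer mixture) | CC1=CC[C@H](C(C)=C)C(C)C1=O | intermediate
4 | lithium enolate of 6-methylcarvone | CC1=CC[C@H](C(C)=C)C(C)=C1[O-].[Li+] | intermediate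
5 | (5R,6R)-2,6-dimethyl-5-(prop-1-en-2-yl)-6-(prop-2-en-1-yl)cyclohex-2-en-1-one | CC1=CC[C@H](C(C)=C)[C@@](C)(CC=C)C1=O | intermediate
6 | potassium (5R,6R)-6-allyl-2,6-dimethyl-5-(prop-1-en-2-yl)cyclohexa-1,3-dien-1-olate | CC=1C=C[C@H](C(C)=C)[C@@](C)(CC=C)C=1[O-].[K+] | intermediate
7 | (5R,6R)-6-allyl-2,6-dimethyl-5-(prop-1-en-2-yl)cyclohexa-1,3-dien-1-yl trifluoromethanesulfonate | CC=1C=C[C@H](C(C)=C)[C@@](C)(CC=C)C=1OS(=O)(=O)C(F)(F)F | intermediate
8 | methyl (5R,6R)-6-allyl-2,6-dimethyl-5-(prop-1-en-2-yl)cyclohexa-1,3-diene-1-carboxylate | CC=1C=C[C@H](C(C)=C)[C@@](C)(CC=C)C=1C(=O)OC | intermediate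
9 | methyl (5R,6R)-6-{3-[bis(3-methylbutan-2-yl)boranyl]propyl}-2,6-dimethyl-5-(prop-1-en-2-yl)cyclohexa-1,3-diene-1-carboxylate | CC=1C=C[C@H](C(C)=C)[C@@](C)(CCCB(C(C)C(C)C)C(C)C(C)C)C=1C(=O)OC | intermediate
10 | methyl (5R,6R)-6-(3-hydroxypropyl)-2,6-dimethyl-5-(prop-1-en-2-yl)cyclohexa-1,3-diene-1-carboxylate | CC=1C=C[C@H](C(C)=C)[C@@](C)(CCCO)C=1C(=O)OC | intermediate
11 | methyl (5R,6R)-2,6-dimethyl-6-(3-oxopropyl)-5-(prop-1-en-2-yl)cyclohexa-1,3-diene-1-carboxylate | CC=1C=C[C@H](C(C)=C)[C@@](C)(CCC=O)C=1C(=O)OC | intermediate
12 | tertiary C4 radical (11 after H-atom addition to the isopropenyl CH2) | CC=1C=C[C@H]([C](C)C)[C@@](C)(CCC=O)C=1C(=O)OC | intermediate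
13 | cyclized C3 alkoxyl radical (trans-fused, O equatorial) | CC=1C=C[C@@H]2C(C)(C)[C@H]([O])CC[C@@]2(C)C=1C(=O)OC | intermediate
14 | methyl (4aS,6R,8aR)-6-hydroxy-2,5,5,8a-tetramethyl-4a,5,6,7,8,8a-hexahydronaphthalene-1-carboxylate | CC=1C=C[C@@H]2C(C)(C)[C@H](O)CC[C@@]2(C)C=1C(=O)OC | intermediate
15 | methyl (4aS,8aR)-2,5,5,8a-tetramethyl-6-oxo-4a,5,6,7,8,8a-hexahydronaphthalene-1-carboxylate | CC=1C=C[C@@H]2C(C)(C)C(=O)CC[C@@]2(C)C=1C(=O)OC | intermediate
16 | methyl (4aS,6S,8aR)-6-hydroxy-2,5,5,8a-tetramethyl-4a,5,6,7,8,8a-hexahydronaphthalene-1-carboxylate | CC=1C=C[C@@H]2C(C)(C)[C@@H](O)CC[C@@]2(C)C=1C(=O)OC | intermediate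
17 | dilithium C3-alkoxide / cross-conjugated ester dienolate of 16 | C=C1C=C[C@@H]2C(C)(C)[C@@H]([O-])CC[C@@]2(C)C1=C([O-])OC.[Li+].[Li+] | intermediate
18 | methyl (1R,4aS,6S,8aR)-6-hydroxy-5,5,8a-trimethyl-2-methylidene-1,2,4a,5,6,7,8,8a-octahydronaphthalene-1-carboxylate | C=C1C=C[C@@H]2C(C)(C)[C@@H](O)CC[C@@]2(C)[C@@H]1C(=O)OC | intermediate
19 | [(1R,4aS,6S,8aR)-6-hydroxy-5,5,8a-trimethyl-2-methylidene-1,2,4a,5,6,7,8,8a-octahydronaphthalen-1-yl]methanol | C=C1C=C[C@@H]2C(C)(C)[C@@H](O)CC[C@@]2(C)[C@@H]1CO | intermediate
20 | umbelliferone (7-hydroxy-2H-chromen-2-one) | Oc1ccc2ccc(=O)oc2c1 | starting material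
21 | 7-{[(1R,4aS,6S,8aR)-6-hydroxy-5,5,8a-trimethyl-2-methylidene-1,2,4a,5,6,7,8,8a-octahydronaphthalen-1-yl]methoxy}-2H-chromen-2-one | C=C1C=C[C@@H]2C(C)(C)[C@@H](O)CC[C@@]2(C)[C@@H]1COc1ccc2ccc(=O)oc2c1 | target

**Count**
Total steps: 12. Longest linear sequence: 12 steps, from (S)-carvone; umbelliferone enters in the last step.

**Steps most likely to fail**

Step 7. The addition of the tertiary radical to the aldehyde is reversible (β-scission of the alkoxyl radical), so reduction of the radical to the isopropyl compound, or hydrogen-atom transfer to the dienoate, may outrun ring closure. The fallback sets out from 11 and returns at 15. Aldehyde 11 would be condensed with NH2OH·HCl in pyridine to the aldoxime F1, which would be dehydrated with Burgess reagent to the nitrile F2. Under the same Fe(acac)3/PhSiH3 conditions, the known HAT-initiated cyclization of alkene-tethered nitriles should add the tertiary radical 6-exo-dig to the C≡N group, an addition that does not revert. The resulting N–H ketimine F3 would be hydrolysed on mildly acidic work-up to ketone 15, and step 8 is then not needed.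

Step 10. The dienolate may be protonated on the face syn to the angular methyl, or at the γ-carbon so that 16 is returned, or γ-deprotonation may be slow. The fallback sets out from 16 and returns at 18, and replaces kinetic by thermodynamic control. The crude material, containing the C9 epimer F4 and 16, would be heated with NaOMe in MeOH, which interconverts 16, F4 and 18 through the same dienolate. Ester 18 is expected to be favoured: its ester is equatorial and its diene is s-trans and semicyclic, whereas in 16 the ester is twisted out of conjugation by quaternary C10 and the C12 methyl and the diene is s-cis and homoannular. Recovered 16 would be recycled.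

Step 12. The activated oxygen may be lost by E2 toward the allylic C9–H, or the SN2 at the β-branched carbon may be sluggish. The fallback sets out from 19 and returns at 21. The primary hydroxyl would be triflated selectively (Tf2O, 2,6-lutidine, CH2Cl2, −78 °C) to the C11 triflate F5. This would be displaced at low temperature by the weakly basic caesium salt of umbelliferone 20 (Cs2CO3, DMF, −20 °C → rt), giving 21.

**Further compounds**
F1 | step 7 | methyl (5R,6R)-6-[3-(hydroxyimino)propyl]-2,6-dimethyl-5-(prop-1-en-2-yl)cyclohexa-1,3-diene-1-carboxylate | CC=1C=C[C@H](C(C)=C)[C@@](C)(CCC=NO)C=1C(=O)OC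
F2 | step 7 | methyl (5R,6R)-6-(2-cyanoethyl)-2,6-dimethyl-5-(prop-1-en-2-yl)cyclohexa-1,3-diene-1-carboxylate | CC=1C=C[C@H](C(C)=C)[C@@](C)(CCC#N)C=1C(=O)OC
F3 | step 7 | methyl (4aS,8aR)-6-imino-2,5,5,8a-tetramethyl-4a,5,6,7,8,8a-hexahydronaphthalene-1-carboxylate | CC=1C=C[C@@H]2C(C)(C)C(=N)CC[C@@]2(C)C=1C(=O)OC
F4 | step 10 | methyl (1S,4aS,6S,8aR)-6-hydroxy-5,5,8a-trimethyl-2-methylidene-1,2,4a,5,6,7,8,8a-octahydronaphthalene-1-carboxylate (C9 epimer of 18) | C=C1C=C[C@@H]2C(C)(C)[C@@H](O)CC[C@@]2(C)[C@H]1C(=O)OC
F5 | step 12 | [(1R,4aS,6S,8aR)-6-hydroxy-5,5,8a-trimethyl-2-methylidene-1,2,4a,5,6,7,8,8a-octahydronaphthalen-1-yl]methyl trifluoromethanesulfonate | C=C1C=C[C@@H]2C(C)(C)[C@@H](O)CC[C@@]2(C)[C@@H]1COS(=O)(=O)C(F)(F)F
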